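The numbers in the tables were computed with made-up constants; the scatter is artificial.

| flask | starting material | second nucleophile | capture agent | solid first nucleophile | remark | time |
|---|---|---|---|---|---|---|
| gamma | 0.010 M | 10 mM | 10 mM | 9.5 mM | run made earlier |  |
| alpha | 0.0050 M | 10 mM | 10 mM | 9.5 mM | run made earlier |  |
| east | 0.010 M | 10.0 mM | 10.0 mM | 9.50 mM | everything together at the start | 12 d |
| west | 0.010 M (fed, over 2.5 d) | 10.0 mM | 10.0 mM | 9.50 mM | all else is in the flask from the start; the feed brings no volume worth counting | 12 d |
| south-east | 0.010 M | 10.0 mM (fed, over 2.5 d) | 10.0 mM | 9.50 mM | all else is in the flask from the start; the feed brings no volume worth counting | 12 d |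

| run | time / d | solvolysis product / % | target / % |
|---|---|---|---|
| gamma | 2.50 | 40.4 | 9.4 |
| gamma | 5.00 | 40.9 | 7.8 |
| gamma | 8.00 | 41.2 | 8.6 |
| gamma | 10.0 | 41.5 | 8.7 |
| gamma | 12.0 | 40.9 | 8.4 |
| alpha | 0.250 | 8.0 | 1.4 |
| alpha | 0.500 | 18.5 | 2.5 |
| alpha | 1.04 | 30.5 | 6.6 |
| alpha | 2.08 | 36.4 | 8.4 |
| alpha | 4.00 | 37.7 | 8.0 |

(standard deviation of a reading: 0.5 percentage points)

1. the flask that comes out highest in amount of solvolysis product, in percent of the starting material charged; "all alike" if 1.5 percentage points covers them all (east / west / south-east / all alike)
2. amount of solvolysis product at the end, in percent of the starting material charged, east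
3. amount of solvolysis product at the end, in percent of the starting material charged, west
4. amount of solvolysis product at the end, in percent of the starting material charged, south-east

- at the start none of the solid first nucleophile is in solution

The easy step is a balance: at the end of the gamma run, 40.9% of solvolysis product and 8.4% of target leave a gap of 50.7%. Suppose a partner charged at 10 mM catches this gap, mole for mole. The selectivity factor S is then the gap over the solvolysis product, divided by the partner's mean concentration (its charge less half of what is consumed): 0.166 /mM. The alpha run gives 0.167 /mM. Both runs held second nucleophile and capture agent equal, so they cannot name the partner.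

East repeats gamma, near 40.9%, and west, with its partner present from the start, is reckoned there too. If the capture agent is the partner, south-east also stays there, which is the floor; with no partner and gamma's target, the ceiling is 91.6%. Now take the second nucleophile as partner. In south-east its concentration is a ramp, and the mean of a ramp over the turnover is its value at the mean time of turnover. The alpha run read half of its last solvolysis value at 0.500 d, so a first-order turnover has a mean time near 0.721 d, where the feed alone gives c(second nucleophile) of 2.89 mM. With gamma's target, this gives 61.9%. Subtracting half of the capture this implies leaves 1.40 mM and gives 74.3%. This tightened bracket stands above east, so south-east is reckoned highest.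

The forecast gives 41% for east, 41.2% for west and 44% for south-east, below the tightened bracket, with south-east highest, reasoning that “South-east has little second nucleophile while most material reacts”.

The simulation gives 41.2% for east, 39.7% for west and 64.7% for south-east, which stands higher and inside the bracket.

    solid first nucleophile ⇌ first nucleophile, rate k1*(cs1 - [first nucleophile]) while solid is left; crystals form when [first nucleophile] > cs1 (solubility = 1.10 mM, k = 3.70 × 10⁻⁵ /s)
    second nucleophile + open intermediate → other capture product (k = 0.00540 /M/s)
    starting material → open intermediate (k = 2.20 × 10⁻⁵ /s)
    open intermediate + capture agent → trapped intermediate (k = 1.00 × 10⁻⁴ /M/s)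
    open intermediate → solvolysis product (k = 3.30 × 10⁻⁵ /s)
    first nucleophile + open intermediate → target (k = 0.00970 /M/s)

In south-east, half of the starting material's turnover was done by 0.365 d, against a feed of 2.5 d, and c(second nucleophile) averaged 0.00372 M over the feed. Other capture product over solvolysis product, 21.0% to 64.7%, divided by S, gives 1.96 mM as the concentration the open intermediate met, less than that average.

With 0.0025 M of starting material in the south-east recipe, the ramp value stays 2.89 mM and consumption leaves 2.51 mM, so S gives 61.9% to 64.7%. That flask gives 60.7%, below this range, with 13.8% of target against the 8.4% reckoned with.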